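A direct plan would allylate the phenol of the ring A aldehyde A1 (to A2), join A2 to a two-carbon aldehyde in an enzymatic acyloin reaction (ketol A3), attach ring B by a Mitsunobu reaction (aryloxy ketone A4), reduce with a bulky hydride (alcohol A5) and deallylate with zerovalent palladium.
Its weakest steps would be three.
The Mitsunobu etherification would ask a hindered 2,6-dimethoxyphenol to displace next to an aryl ketone, where enolisation and elimination threaten C8 once both fragments are invested.
The hydride reduction would leave C7 to the acyclic Felkin–Anh bias of the substrate alone.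
The allylation and deallylation would spend two of five steps without gain, the second on the final compound beside the C-allyl group of ring B.

The retrosynthesis cuts C7–H last (hydrogen transfer from a chiral catalyst), then ring A at C1–C6 and C2–C3 into 3,4-dimethoxyfuran and a terminal ynone, and the C8–O bond first (SN2 on a lactate sulfonate).
Ring B is bought; ring A arises last, from a furan.
Ring A allows this: C3–OH beside the C4 and C5 methoxy groups, hydrogen at C2 and C6 and the carbonyl-level C7 on C1 are the print of 3,4-dimethoxyfuran (C3 to C6 and its oxygen, the future phenol) on an alkynyl ketone (C1, C2).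
So no phenol is masked, the aryl ether is made on a simple ester before any ketone exists, and C7 is set by a chiral catalyst, not by substrate bias; a ketone is still reduced, but not under substrate control.

Key step: step 4

Assumption: ethyl (S)-2-(tosyloxy)propanoate and 3,4-dimethoxyfuran are taken as purchasable; the first is otherwise one tosylation away from ethyl (S)-lactate.

Step 1
Reactants: 1 4-allyl-2,6-dimethoxyphenol; 2 ethyl (S)-2-(tosyloxy)propanoate
Product: 3 ethyl (R)-2-(4-allyl-2,6-dimethoxyphenoxy)propanoate
Conditions: K2CO3, MeCN, 70 °C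
Reagents that add atoms: none
Why: Williamson-type SN2 displacement of the α-sulfonyloxy ester by the phenoxide with inversion at the future C8 (the classical entry to 2-aryloxypropanoates), the adjacent ester carbonyl accelerating substitution enough that the 2,6-disubstituted phenoxide should react under conditions that do not racemise the product.

Step 2
Reactants: 3 ethyl (R)-2-(4-allyl-2,6-dimethoxyphenoxy)propanoate
Product: 4 (R)-2-(4-allyl-2,6-dimethoxyphenoxy)-N-methoxy-N-methylpropanamide
Conditions: MeNH(OMe)·HCl, i-PrMgCl, THF, −20 °C
Reagents that add atoms: N,O-dimethylhydroxylamine hydrochloride, CNOC.Cl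
Why: Aminolysis of the ester by the chloromagnesium amide made in the flask (Weinreb amide synthesis), which is fast at −20 °C, where the α-aryloxy stereocentre should not be deprotonated.

Step 3
Reactants: 4 (R)-2-(4-allyl-2,6-dimethoxyphenoxy)-N-methoxy-N-methylpropanamide
Product: 5 (R)-4-(4-allyl-2,6-dimethoxyphenoxy)pent-1-yn-3-one
Conditions: HC≡CMgBr, THF, −10 to 0 °C; inverse quench into cold 1 M HCl
Reagents that add atoms: ethynylmagnesium bromide, C#C[Mg]Br
Why: Weinreb ketone synthesis, in which the chelated tetrahedral magnesium adduct blocks a second addition and releases the ynone only in the acidic quench, which also protonates the liberated amine before it can add to the triple bond, so that C8 should keep its configuration.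

Step 4
Reactants: 5 (R)-4-(4-allyl-2,6-dimethoxyphenoxy)pent-1-yn-3-one; 6 3,4-dimethoxyfuran
Product: 8 (R)-2-(4-allyl-2,6-dimethoxyphenoxy)-1-(3-hydroxy-4,5-dimethoxyphenyl)propan-1-one, via oxanorbornadiene cycloadduct 7 (not isolated)
Conditions: 6 (excess), toluene, 60 °C; concentrate; then TsOH·H2O (cat.), CH2Cl2, 0 °C to rt
Reagents that add atoms: none
Why: Thermal [4+2] cycloaddition of the electron-rich diene 6 across the electron-poor triple bond of 5 gives the 7-oxanorbornadiene 7, and acid then breaks the bridge C–O bond at the bridgehead next to the acyl-bearing carbon, because that cation is an oxocarbenium ion on a methoxy-bearing carbon and keeps the ketone at a nodal position, so the oxygen stays on the other bridgehead and loss of its proton gives the phenol. The closest known reaction type is the Diels–Alder reaction of furans with acetylenic ketones and esters followed by isomerisation of the 7-oxanorbornadiene to a 3-hydroxyaryl ketone or ester. Ring A closes by intermolecular cycloaddition, which forms C1–C6 and C2–C3 (ring A numbering) in one step, and it is aromatised by opening of the oxygen bridge with no loss of atoms, so the furan oxygen becomes the free C3 phenol. No stereocentre is created in the product, since the two bridgehead centres of 7 vanish on aromatisation, and C8 should survive neutral heating and brief catalytic acid. The step needs regioselective bridge opening (3-hydroxy, not 2-hydroxy), which the C7 ketone secures as described, and cycloaddition in preference to conjugate addition of the furan α-carbon, which the absence of any Lewis acid during the heating favours; the symmetry of 6 removes any regiochemical question in the cycloaddition, and the allyl group of ring B is no dienophile for 6.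

Step 5
Reactants: 8 (R)-2-(4-allyl-2,6-dimethoxyphenoxy)-1-(3-hydroxy-4,5-dimethoxyphenyl)propan-1-one
Product: 9 (1R,2R)-2-(4-allyl-2,6-dimethoxyphenoxy)-1-(3-hydroxy-4,5-dimethoxyphenyl)propan-1-ol
Conditions: RuCl[(S,S)-TsDPEN](p-cymene) (cat.), HCO2H/Et3N (5:2), DMF, 25 °C
Reagents that add atoms: none
Why: Noyori–Ikariya asymmetric transfer hydrogenation of an aryl ketone, in which the chiral ruthenium hydride chooses the carbonyl face through its aryl-recognising six-membered transition state, so that the (S,S) catalyst should give (7R) by catalyst control (here matched with the Felkin–Anh preference of the (8R) ketone) and hence the threo (7R,8R) alcohol, while the free phenol and the allyl group are inert to this hydride.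

Compound list
1 | 4-allyl-2,6-dimethoxyphenol | C=CCc1cc(OC)c(O)c(OC)c1 | starting material
2 | ethyl (S)-2-(tosyloxy)propanoate | C[C@H](OS(=O)(=O)c1ccc(C)cc1)C(=O)OCC | starting material
3 | ethyl (R)-2-(4-allyl-2,6-dimethoxyphenoxy)propanoate | C=CCc1cc(OC)c(O[C@H](C)C(=O)OCC)c(OC)c1 | intermediate
4 | (R)-2-(4-allyl-2,6-dimethoxyphenoxy)-N-methoxy-N-methylpropanamide | C=CCc1cc(OC)c(O[C@H](C)C(=O)N(C)OC)c(OC)c1 | intermediate
5 | (R)-4-(4-allyl-2,6-dimethoxyphenoxy)pent-1-yn-3-one | C=CCc1cc(OC)c(O[C@H](C)C(=O)C#C)c(OC)c1 | intermediate
6 | 3,4-dimethoxyfuran | COc1cocc1OC | starting material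
7 | (2R)-2-(4-allyl-2,6-dimethoxyphenoxy)-1-(5,6-dimethoxy-7-oxabicyclo[2.2.1]hepta-2,5-dien-2-yl)propan-1-one (both bridgehead diastereomers) | C=CCc1cc(OC)c(O[C@H](C)C(=O)C2=CC3OC2C(OC)=C3OC)c(OC)c1 | intermediate
8 | (R)-2-(4-allyl-2,6-dimethoxyphenoxy)-1-(3-hydroxy-4,5-dimethoxyphenyl)propan-1-one | C=CCc1cc(OC)c(O[C@H](C)C(=O)c2cc(O)c(OC)c(OC)c2)c(OC)c1 | intermediate
9 | (1R,2R)-2-(4-allyl-2,6-dimethoxyphenoxy)-1-(3-hydroxy-4,5-dimethoxyphenyl)propan-1-ol | C=CCc1cc(OC)c(O[C@H](C)[C@H](O)c2cc(O)c(OC)c(OC)c2)c(OC)c1 | target

Total step count: 5. Longest linear sequence: 5 steps (1 to 9).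

Steps most likely to fail

Step 4. The furan may add through its α-carbon to the ynone in a conjugate sense instead of cycloadding, or the oxygen bridge of the cycloadduct may open toward the ketone-bearing side and place the hydroxyl at C2. Ring A would then be brought in ready-made as a nucleophile. The fallback sets out from Weinreb amide 4 and returns at ketone 8. Commercial 5-bromo-2,3-dimethoxybenzaldehyde would be oxidised with mCPBA (Baeyer–Villiger reaction) to 5-bromo-2,3-dimethoxyphenyl formate F1 and hydrolysed with aqueous NaOH to 5-bromo-2,3-dimethoxyphenol F2. Deprotonation with MeLi and bromine–lithium exchange with t-BuLi (THF, −78 °C) would give lithium 5-lithio-2,3-dimethoxyphenolate F3. Addition of F3 to 4 and acidic work-up should give 8.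

Step 5. Hydrogen transfer to the electron-rich, phenolic ketone may be slow enough for triethylamine to epimerise C8, or the catalyst may not fully override the substrate, so that erythro isomer is formed. C7 would then be made by carbon–carbon bond formation instead of reduction. The fallback sets out from ester 3 and ends at the target 9. Reduction with i-Bu2AlH (CH2Cl2, −78 °C) would give (R)-2-(4-allyl-2,6-dimethoxyphenoxy)propanal F4. Addition of the aryl dianion F3 (made as described for step 4) to F4 precomplexed with MgBr2·OEt2 at −78 °C should pass through the five-membered magnesium chelate of the aldehyde oxygen and the aryloxy oxygen (Cram chelate control). Attack past the C8 hydrogen should then give the threo alcohol 9 directly.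

Step 3. The terminal ynone may suffer conjugate addition of the liberated N,O-dimethylhydroxylamine during the quench, or the basic Grignard reagent may enolise C8. The alkyne terminus would then be capped and the ynone unveiled in a separate operation. The fallback sets out from 4 and returns at ynone 5. LiC≡CSiMe3 (THF, −78 °C) would give (R)-4-(4-allyl-2,6-dimethoxyphenoxy)-1-(trimethylsilyl)pent-1-yn-3-one F5, which is shielded at the β-carbon. Bu4NF buffered with AcOH (THF, −20 °C) would then remove the silyl group to give 5.

Further compounds
F1 | step 4 | 5-bromo-2,3-dimethoxyphenyl formate | O=COc1cc(Br)cc(OC)c1OC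
F2 | step 4 | 5-bromo-2,3-dimethoxyphenol | Oc1cc(Br)cc(OC)c1OC
F3 | step 4 | lithium 5-lithio-2,3-dimethoxyphenolate | [Li]c1cc([O-])c(OC)c(OC)c1.[Li+]
F4 | step 5 | (R)-2-(4-allyl-2,6-dimethoxyphenoxy)propanal | C=CCc1cc(OC)c(O[C@H](C)C=O)c(OC)c1
F5 | step 3 | (R)-4-(4-allyl-2,6-dimethoxyphenoxy)-1-(trimethylsilyl)pent-1-yn-3-one | C=CCc1cc(OC)c(O[C@H](C)C(=O)C#C[Si](C)(C)C)c(OC)c1
A1 | direct plan | 3-hydroxy-4,5-dimethoxybenzaldehyde | O=Cc1cc(O)c(OC)c(OC)c1
A2 | direct plan | 3-(allyloxy)-4,5-dimethoxybenzaldehyde | O=Cc1cc(OCC=C)c(OC)c(OC)c1
A3 | direct plan | (S)-1-[3-(allyloxy)-4,5-dimethoxyphenyl]-2-hydroxypropan-1-one | C[C@H](O)C(=O)c1cc(OCC=C)c(OC)c(OC)c1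
A4 | direct plan | (R)-2-(4-allyl-2,6-dimethoxyphenoxy)-1-[3-(allyloxy)-4,5-dimethoxyphenyl]propan-1-one | C=CCc1cc(OC)c(O[C@H](C)C(=O)c2cc(OCC=C)c(OC)c(OC)c2)c(OC)c1
A5 | direct plan | (1R,2R)-2-(4-allyl-2,6-dimethoxyphenoxy)-1-[3-(allyloxy)-4,5-dimethoxyphenyl]propan-1-ol | C=CCc1cc(OC)c(O[C@H](C)[C@H](O)c2cc(OCC=C)c(OC)c(OC)c2)c(OC)c1
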